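**Plan**
- Retrosynthesis: after global hydrogenolysis, both aryl–C4 bonds of the upper flavan are cut (C4–C8 of ring D, then C4–C4a of ring A), which unmasks C4 as an aldehyde carbon. This leaves (S)-3-aryl-3-aryloxypropanal 7 and benzylated (−)-epigallocatechin 9; 7 is cut further at O1–C2 (Mitsunobu) and C2–C3 (allylation).
- Enabling feature: C4 is a diarylmethine at the aldehyde oxidation level, flanked by C4a of ring A (para to O7, ortho to O1, the most nucleophilic carbon of a resorcinol ether) and by C8 of the phloroglucinol-type ring D. One aldehyde can therefore be arylated twice, first by the tethered ring A, then by ring D.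
- Forward order: the chain O1–C2–C3–C4 is built on the ring B aldehyde; ring C is closed through C4–C4a and the resulting cyclic cation is captured by 9 in the same flask; rings D, E and F come intact from the chiral pool.
- Stereochemistry: C2 from a Keck allylation (R) followed by Mitsunobu inversion (S); C4 from axial capture of the cyclic cation trans to the 2-aryl group; C2 and C3 of the lower unit from (−)-epigallocatechin.
- Helper: ring B carries benzyl carbonates in place of ethers so that C2 cannot ionise in the Mitsunobu and acid steps; they leave with the benzyl ethers in the final hydrogenolysis.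

Key step: step 6

Remark: the target is read as (2S)-7,3',4'-trihydroxyflavan-(4β→8)-(−)-epigallocatechin, i.e. 2,4-trans (2S,4R) in the upper unit and 2,3-cis (2R,3R) in the lower unit; compounds 1, 4 and 8 are taken as commercial.

**Route**

Step 1
Reactants: 1 3,4-dihydroxybenzaldehyde
Product: 2 3,4-bis(benzyloxycarbonyloxy)benzaldehyde
Conditions: CbzCl (2.2 equiv), Et3N (2.5 equiv), CH2Cl2, 0 °C → rt
Reagents that add atoms: benzyl chloroformate, O=C(Cl)OCc1ccccc1
Why: O-acylation of both phenols with a chloroformate should proceed cleanly, and the two carbonates turn ring B from a donor into a weak acceptor for the later steps while remaining cleavable by hydrogenolysis.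

Step 2
Reactants: 2 3,4-bis(benzyloxycarbonyloxy)benzaldehyde
Product: 3 (R)-1-[3,4-bis(benzyloxycarbonyloxy)phenyl]but-3-en-1-ol
Conditions: allylSnBu3 (1.2 equiv), (R)-BINOL (20 mol %), Ti(OiPr)4 (10 mol %), 4 Å MS, CH2Cl2, −20 °C; aq NaHCO3
Reagents that add atoms: allyltributylstannane, C=CC[Sn](CCCC)(CCCC)CCCC
Why: In this Keck asymmetric allylation the (R)-BINOL–titanium alkoxide Lewis acid is expected to direct allyl transfer from tin to the Re face of the aryl aldehyde and so set the (R)-carbinol, under neutral conditions that spare the aryl carbonates.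

Step 3
Reactants: 3 (R)-1-[3,4-bis(benzyloxycarbonyloxy)phenyl]but-3-en-1-ol; 4 3-(benzyloxy)phenol
Product: 5 (S)-4-[3-(benzyloxy)phenoxy]-4-[3,4-bis(benzyloxycarbonyloxy)phenyl]but-1-ene
Conditions: PPh3 (1.5 equiv), DIAD (1.5 equiv), toluene, 0 °C → rt
Reagents that add atoms: none
Why: In this Mitsunobu etherification the phenol displaces the oxyphosphonium group in an SN2 step with inversion, (R) to (S), and the acceptor-substituted ring B should suppress the SN1 leakage that erodes such inversions in alkoxy-substituted benzylic alcohols.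

Step 4
Reactants: 5 (S)-4-[3-(benzyloxy)phenoxy]-4-[3,4-bis(benzyloxycarbonyloxy)phenyl]but-1-ene
Product: 7 (S)-3-[3-(benzyloxy)phenoxy]-3-[3,4-bis(benzyloxycarbonyloxy)phenyl]propanal, via the vicinal diol 6 (not isolated)
Conditions: OsO4 (2 mol %), NaIO4 (4 equiv), 2,6-lutidine, dioxane/H2O 3:1, rt
Reagents that add atoms: osmium tetroxide, O=[Os](=O)(=O)=O (transfers the oxygen); sodium periodate, [Na+].[O-]I(=O)(=O)=O (restores it)
Why: In this Lemieux–Johnson oxidation catalytic osmylation of the only alkene gives diol 6, which periodate cleaves in situ to the aldehyde with loss of formaldehyde, under buffered conditions that should neither touch the stereocenter nor provoke β-elimination of the aryloxy group.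

Step 5
Reactants: 8 (−)-epigallocatechin
Product: 9 5,7,3',4',5'-penta-O-benzyl-(−)-epigallocatechin
Conditions: BnBr (5.5 equiv), K2CO3 (6 equiv), DMF, 0 °C → rt, argon
Reagents that add atoms: benzyl bromide, BrCc1ccccc1
Why: Williamson etherification under carbonate base should benzylate the five phenols only, because the base is too weak to deprotonate the secondary 3-OH, and it leaves both stereocenters of ring F untouched.

Step 6
Reactants: 7 (S)-3-[3-(benzyloxy)phenoxy]-3-[3,4-bis(benzyloxycarbonyloxy)phenyl]propanal; 9 5,7,3',4',5'-penta-O-benzyl-(−)-epigallocatechin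
Product: 12 (2R,3R)-5,7-bis(benzyloxy)-8-[(2S,4R)-7-(benzyloxy)-2-{3,4-bis[(benzyloxycarbonyl)oxy]phenyl}chroman-4-yl]-2-[3,4,5-tris(benzyloxy)phenyl]chroman-3-ol, via flavan-4-ol 10 (not isolated), via flavan-4-yl cation 11 (not isolated)
Conditions: Sc(OTf)3 (10 mol %), 9 (3 equiv), 4 Å MS, CH2Cl2, −20 → 0 °C, slow addition of 7; then Et3N
Reagents that add atoms: none
Why: Sc(OTf)3 activates the aldehyde of 7, the tethered ring A attacks it with the carbon para to its benzyloxy group and ortho to the ether oxygen (the future C4a) to give flavan-4-ol 10, and the doubly oxygen-activated benzylic C–O bond of 10 ionises under the same catalyst to cation 11, which C8 of ring D of 9 captures with loss of a proton. The closest known reaction types are the acid-mediated twofold arylation of an aldehyde (Baeyer condensation, here with one arene tethered) and, for the second half, the Lewis-acid condensation of 4-oxygenated flavans with 5,7-di-O-benzylflavan-3-ols. Ring C closes in a 6-exo-trig Friedel–Crafts hydroxyalkylation with respect to the carbonyl group, which forms the C4–C4a bond. C2 is carried over from 7, since the carbonate-bearing ring B gives little stabilisation to a cation at C2, and C4 is set when 9 adds pseudo-axially to the sofa-shaped cation 11, syn to the axial hydrogen at C2 and hence trans to the equatorial 2-aryl group, which should give the (2S,4R) isomer. The step needs ring closure to outrun attack of 9 on the free aldehyde (six-membered tether, slow addition of 7), closure para and not ortho to the benzyloxy group (the ortho site lies between two oxygens), and attack through C8 and not C6 of 9 (the usual preference of 5,7-di-O-benzylated flavan-3-ols); the excess of 9 suppresses self-condensation of 11.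

Step 7
Reactants: 12 (2R,3R)-5,7-bis(benzyloxy)-8-[(2S,4R)-7-(benzyloxy)-2-{3,4-bis[(benzyloxycarbonyl)oxy]phenyl}chroman-4-yl]-2-[3,4,5-tris(benzyloxy)phenyl]chroman-3-ol
Product: 13 (2R,3R)-8-[(2S,4R)-2-(3,4-dihydroxyphenyl)-7-hydroxychroman-4-yl]-2-(3,4,5-trihydroxyphenyl)chromane-3,5,7-triol
Conditions: H2 (1 atm), Pd(OH)2/C, THF/MeOH/H2O, rt; filtration under argon, lyophilisation
Reagents that add atoms: none
Why: Catalytic hydrogenolysis should cleave the six benzyl ethers and the two benzyl carbonates (the latter through aryl hydrogen carbonates that lose CO2) without touching any stereocenter.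

**Compound list**

1 | 3,4-dihydroxybenzaldehyde | O=Cc1ccc(O)c(O)c1 | starting material
2 | 3,4-bis(benzyloxycarbonyloxy)benzaldehyde | O=Cc1ccc(OC(=O)OCc2ccccc2)c(OC(=O)OCc2ccccc2)c1 | intermediate
3 | (R)-1-[3,4-bis(benzyloxycarbonyloxy)phenyl]but-3-en-1-ol | C=CC[C@@H](O)c1ccc(OC(=O)OCc2ccccc2)c(OC(=O)OCc2ccccc2)c1 | intermediate
4 | 3-(benzyloxy)phenol | Oc1cccc(OCc2ccccc2)c1 | starting material
5 | (S)-4-[3-(benzyloxy)phenoxy]-4-[3,4-bis(benzyloxycarbonyloxy)phenyl]but-1-ene | C=CC[C@H](Oc1cccc(OCc2ccccc2)c1)c1ccc(OC(=O)OCc2ccccc2)c(OC(=O)OCc2ccccc2)c1 | intermediate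
6 | (4S)-4-[3-(benzyloxy)phenoxy]-4-[3,4-bis(benzyloxycarbonyloxy)phenyl]butane-1,2-diol (both C2 epimers) | OCC(O)C[C@H](Oc1cccc(OCc2ccccc2)c1)c1ccc(OC(=O)OCc2ccccc2)c(OC(=O)OCc2ccccc2)c1 | intermediate (not isolated)
7 | (S)-3-[3-(benzyloxy)phenoxy]-3-[3,4-bis(benzyloxycarbonyloxy)phenyl]propanal | O=CC[C@H](Oc1cccc(OCc2ccccc2)c1)c1ccc(OC(=O)OCc2ccccc2)c(OC(=O)OCc2ccccc2)c1 | intermediate
8 | (−)-epigallocatechin, (2R,3R) | Oc1cc(O)c2c(c1)O[C@H](c1cc(O)c(O)c(O)c1)[C@H](O)C2 | starting material
9 | 5,7,3',4',5'-penta-O-benzyl-(−)-epigallocatechin | C(c3ccccc3)Oc1cc(OCc3ccccc3)c2c(c1)O[C@H](c1cc(OCc3ccccc3)c(OCc3ccccc3)c(OCc3ccccc3)c1)[C@H](O)C2 | intermediate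
10 | (2S)-7-(benzyloxy)-2-[3,4-bis(benzyloxycarbonyloxy)phenyl]chroman-4-ol (both C4 epimers) | C(c3ccccc3)Oc1ccc2c(c1)O[C@H](c1ccc(OC(=O)OCc3ccccc3)c(OC(=O)OCc3ccccc3)c1)CC2O | intermediate (not isolated)
11 | (2S)-7-(benzyloxy)-2-[3,4-bis(benzyloxycarbonyloxy)phenyl]chroman-4-ylium | C(c3ccccc3)Oc1ccc2c(c1)O[C@H](c1ccc(OC(=O)OCc3ccccc3)c(OC(=O)OCc3ccccc3)c1)C[CH+]2 | intermediate (not isolated)
12 | (2R,3R)-5,7-bis(benzyloxy)-8-[(2S,4R)-7-(benzyloxy)-2-{3,4-bis[(benzyloxycarbonyl)oxy]phenyl}chroman-4-yl]-2-[3,4,5-tris(benzyloxy)phenyl]chroman-3-ol | C(c3ccccc3)Oc1ccc2c(c1)O[C@H](c1ccc(OC(=O)OCc3ccccc3)c(OC(=O)OCc3ccccc3)c1)C[C@H]2c1c(OCc3ccccc3)cc(OCc3ccccc3)c2c1O[C@H](c1cc(OCc3ccccc3)c(OCc3ccccc3)c(OCc3ccccc3)c1)[C@H](O)C2 | intermediate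
13 | (2R,3R)-8-[(2S,4R)-2-(3,4-dihydroxyphenyl)-7-hydroxychroman-4-yl]-2-(3,4,5-trihydroxyphenyl)chromane-3,5,7-triol | Oc1ccc2c(c1)O[C@H](c1ccc(O)c(O)c1)C[C@H]2c1c(O)cc(O)c2c1O[C@H](c1cc(O)c(O)c(O)c1)[C@H](O)C2 | target

**Totals**
Total step count: 7. Longest linear sequence: 6 steps (steps 1, 2, 3, 4, 6, 7); step 5 prepares the second fragment.

**Steps most likely to fail**

1. Step 6. The aryloxy group may be lost from the acid-activated aldehyde by β-elimination before ring closure, or 9 may attack the open-chain aldehyde first, so that C4 is no longer set in the capture of a cyclic cation and the trans selectivity erodes. The fallback sets out from 7 and separates the two events. Pinnick oxidation (NaClO2, NaH2PO4, 2-methyl-2-butene, t-BuOH/H2O) should give (S)-3-[3-(benzyloxy)phenoxy]-3-[3,4-bis(benzyloxycarbonyloxy)phenyl]propanoic acid F1. Intramolecular Friedel–Crafts acylation through the mixed trifluoroacetic anhydride (TFAA, then cat. TfOH, CH2Cl2, 0 °C) forms the same C4–C4a bond with a far stronger electrophile and should give (S)-7-(benzyloxy)-2-[3,4-bis(benzyloxycarbonyloxy)phenyl]chroman-4-one F2. Luche reduction (NaBH4, CeCl3·7H2O, THF/MeOH, −40 °C) then leads back to the route at 10, now isolated, which is condensed with 9 under the Sc(OTf)3 conditions of step 6 to reach 12.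

2. Step 3. The activated benzylic, homoallylic alcohol may eliminate to the conjugated 1-arylbuta-1,3-diene, or the displacement may lose part of its inversion. The fallback sets out from 2 and avoids any substitution at the stereocenter. Keck allylation with (S)-BINOL in place of (R)-BINOL should give (S)-1-[3,4-bis(benzyloxycarbonyloxy)phenyl]but-3-en-1-ol F3. Its O–H bond is then arylated by a copper-catalysed oxidative coupling of the Chan–Lam type (potassium [3-(benzyloxy)phenyl]trifluoroborate, Cu(OAc)2, DMAP, 4 Å MS, O2, CH2Cl2, rt). The C–O bond of the carbinol is never broken, so configuration is retained, and the sequence returns to the route at 5.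

3. Step 5. Exhaustive benzylation under base may be accompanied by epimerisation at C2 through ring opening, air oxidation of the pyrogallol ring and C-benzylation of ring D. The fallback sets out from 8 and 7 and leaves the lower unit unprotected. The condensation of step 6 is run on free 8 in excess (Sc(OTf)3, THF/HFIP, 0 °C) and should give (2R,3R)-8-[(2S,4R)-7-(benzyloxy)-2-{3,4-bis[(benzyloxycarbonyl)oxy]phenyl}chroman-4-yl]-2-(3,4,5-trihydroxyphenyl)chromane-3,5,7-triol F4. The 4→6 regioisomer expected alongside it would have to be separated. Hydrogenolysis under the conditions of step 7 returns to the route at 13.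

**Further compounds**

F1 | step 6 | (S)-3-[3-(benzyloxy)phenoxy]-3-[3,4-bis(benzyloxycarbonyloxy)phenyl]propanoic acid | OC(=O)C[C@H](Oc1cccc(OCc2ccccc2)c1)c1ccc(OC(=O)OCc2ccccc2)c(OC(=O)OCc2ccccc2)c1
F2 | step 6 | (S)-7-(benzyloxy)-2-[3,4-bis(benzyloxycarbonyloxy)phenyl]chroman-4-one | C(c3ccccc3)Oc1ccc2c(c1)O[C@H](c1ccc(OC(=O)OCc3ccccc3)c(OC(=O)OCc3ccccc3)c1)CC2=O
F3 | step 3 | (S)-1-[3,4-bis(benzyloxycarbonyloxy)phenyl]but-3-en-1-ol | C=CC[C@H](O)c1ccc(OC(=O)OCc2ccccc2)c(OC(=O)OCc2ccccc2)c1
F4 | step 5 | (2R,3R)-8-[(2S,4R)-7-(benzyloxy)-2-{3,4-bis[(benzyloxycarbonyl)oxy]phenyl}chroman-4-yl]-2-(3,4,5-trihydroxyphenyl)chromane-3,5,7-triol | C(c3ccccc3)Oc1ccc2c(c1)O[C@H](c1ccc(OC(=O)OCc3ccccc3)c(OC(=O)OCc3ccccc3)c1)C[C@H]2c1c(O)cc(O)c2c1O[C@H](c1cc(O)c(O)c(O)c1)[C@H](O)C2
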